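Everything rests on cutting ring C of the chlorinated isoflavone unit at C8a–O1, C4a–C4 and O1–C2. The feature exploited is that ring A carries O1 at C8a and the C4 ketone at the adjacent C4a, with the C5 oxygen flanking C4a: an aryne spanning C8a–C4a accepts both atoms, and its lone methoxy neighbour decides which goes where. In one operation 3,5-dimethoxybenzyne, freed from an ortho-silyl aryl triflate, inserts into the C–O bond of (E)-2-(4-bromophenyl)-3-methoxyacrylic acid and the resulting phenoxide closes the pyranone. C8 chlorination, copper-catalysed etherification with 8-hydroxygenistein trimethyl ether and global demethylation finish the synthesis.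

Key step: step 7

Remark: the target is achiral and no stereocentre is set; the E enol ether of 11, 12 and 14 is the only stereochemical element and disappears in step 7.

Step 1
Reactants: 1 3,5-dimethoxyphenol
Product: 2 3,5-dimethoxyphenyl isopropylcarbamate
Conditions: i-PrNCO, Et3N (cat.), CH2Cl2, rt
Reagents that add atoms: isopropyl isocyanate, CC(C)N=C=O
Why: Amine-catalysed addition of the phenol O–H across the isocyanate (carbamoylation) should be clean for an electron-rich phenol and installs a group that both directs metalation and is removed under mild base.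

Step 2
Reactants: 2 3,5-dimethoxyphenyl isopropylcarbamate
Product: 6 3,5-dimethoxy-2-(trimethylsilyl)phenyl isopropylcarbamate, via N-silyl carbamate 3 (not isolated), via aryllithium 4 (not isolated), via N-silyl arylsilane 5 (not isolated)
Conditions: TBSOTf, TMEDA, Et2O, 0 °C → rt; n-BuLi, TMEDA, −78 °C; TMSCl, −78 °C → rt; aq NaHSO4
Reagents that add atoms: chlorotrimethylsilane, C[Si](C)(C)Cl
Why: Directed ortho-metalation: after transient N-silylation the carbamate steers n-BuLi to C2, which is flanked by the carbamate and a methoxy group (C6 is equivalent by symmetry, C4 lacks the carbamate), TMSCl traps the aryllithium, and the N–Si bond is hydrolysed on acidic work-up.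

Step 3
Reactants: 6 3,5-dimethoxy-2-(trimethylsilyl)phenyl isopropylcarbamate
Product: 8 3,5-dimethoxy-2-(trimethylsilyl)phenyl trifluoromethanesulfonate, via silyl phenol 7 (not isolated)
Conditions: DBU, Et2NH, MeCN, 40 °C; then PhNTf2, rt
Reagents that add atoms: N-phenylbis(trifluoromethanesulfonimide), O=S(=O)(N(c1ccccc1)S(=O)(=O)C(F)(F)F)C(F)(F)F
Why: DBU removes the carbamate N–H and triggers E1cB loss of isopropyl isocyanate, which Et2NH traps as a urea, and the freed phenoxide is sulfonylated by PhNTf2 (aryl triflate formation) without disturbing the C–Si bond.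

Step 4
Reactants: 9 methyl 4-bromophenylacetate
Product: 10 methyl (Z)-2-(4-bromophenyl)-3-hydroxyacrylate (enol form of the formyl ester)
Conditions: NaH, HCO2Me, THF, 0 °C → rt; then aq HCl
Reagents that add atoms: methyl formate, COC=O
Why: Crossed Claisen condensation of the ester enolate with non-enolisable methyl formate, driven by deprotonation of the product to its stabilised sodium enolate.

Step 5
Reactants: 10 methyl (Z)-2-(4-bromophenyl)-3-hydroxyacrylate
Product: 11 methyl (E)-2-(4-bromophenyl)-3-methoxyacrylate
Conditions: Me2SO4, K2CO3, DMF, rt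
Reagents that add atoms: dimethyl sulfate, COS(=O)(=O)OC
Why: O-alkylation of the potassium enolate by a hard electrophile in a dipolar aprotic solvent should give the enol ether, normally as the E isomer (methoxy anti to the ester) for 2-aryl-3-methoxyacrylates; the geometry has no bearing on step 7.

Step 6
Reactants: 11 methyl (E)-2-(4-bromophenyl)-3-methoxyacrylate
Product: 12 (E)-2-(4-bromophenyl)-3-methoxyacrylic acid
Conditions: LiOH·H2O, THF/MeOH/H2O, 40 °C; then 1 M HCl, 0 °C
Reagents that add atoms: lithium hydroxide (hydroxide oxygen), [Li+].[OH-]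
Why: Saponification by acyl substitution at the ester carbonyl; the β-methoxyacrylate is a vinylogous carbonate that resists conjugate attack by hydroxide, and cold mild acidification spares the enol ether.

Step 7
Reactants: 8 3,5-dimethoxy-2-(trimethylsilyl)phenyl trifluoromethanesulfonate; 12 (E)-2-(4-bromophenyl)-3-methoxyacrylic acid
Product: 15 3-(4-bromophenyl)-5,7-dimethoxy-4H-chromen-4-one, via 3,5-dimethoxybenzyne 13 (not isolated), via keto phenoxide 14 (not isolated)
Conditions: CsF (4 equiv), 8 (1.5 equiv), THF, 125 °C, sealed tube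
Reagents that add atoms: none
Why: Fluoride strips the silyl group from 8 and triflate leaves to give aryne 13; the cesium carboxylate of 12 adds through oxygen to the aryne carbon remote from the neighbouring methoxy group, and the aryl anion thus placed beside that methoxy group attacks the ester carbonyl through a four-membered alkoxide that opens to keto phenoxide 14, a net O-to-C acyl shift. The closest known reaction type is the insertion of arynes into the C–O bond of carboxylic acids to give ortho-hydroxyaryl ketones, which with unsaturated acids is followed in the same flask by oxa-Michael ring closure. Ring C closes by 6-endo-trig addition of the phenoxide oxygen to the methoxy-bearing alkene carbon, and the enolate then expels methoxide (addition–elimination, E1cB) to give the 4-pyranone, so the alkene geometry of 12 is immaterial. No stereocentre is created. The step needs oxygen at C8a and the acyl carbon at C4a: the single methoxy substituent flanking the aryne polarises and distorts the triple bond so that the nucleophile enters at the distal carbon and the anion is inductively stabilised next to oxygen, and with hydrogen on the other flank nothing opposes this bias, while C8 stays unsubstituted for the later chlorination. Acyl transfer must also outrun protonation of the aryl anion, which the aprotic medium, the excess of aryne precursor and the high temperature should favour.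

Step 8
Reactants: 15 3-(4-bromophenyl)-5,7-dimethoxy-4H-chromen-4-one
Product: 16 3-(4-bromophenyl)-8-chloro-5,7-dimethoxy-4H-chromen-4-one
Conditions: NCS (1.05 equiv), DMF, rt → 50 °C
Reagents that add atoms: N-chlorosuccinimide, O=C1CCC(=O)N1Cl
Why: Electrophilic aromatic substitution: C8 is ortho to the C7 methoxy group and to O1 and para to the C5 methoxy group, and 5,7-dialkoxychromones are halogenated there in preference to C6, which is hemmed in by two methoxy groups, while the bromophenyl ring and the pyranone are too electron-poor to compete.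

Step 9
Reactants: 17 genistein
Product: 18 5,7-dimethoxy-3-(4-methoxyphenyl)-4H-chromen-4-one
Conditions: Me2SO4 (excess), K2CO3, DMF, 60 °C
Reagents that add atoms: dimethyl sulfate, COS(=O)(=O)OC
Why: Williamson etherification of the three phenols; the chelated C5 hydroxyl reacts last, hence the excess reagent and the warming.

Step 10
Reactants: 18 5,7-dimethoxy-3-(4-methoxyphenyl)-4H-chromen-4-one
Product: 19 8-bromo-5,7-dimethoxy-3-(4-methoxyphenyl)-4H-chromen-4-one
Conditions: NBS (1.0 equiv), DMF, 0 °C → rt
Reagents that add atoms: N-bromosuccinimide, O=C1CCC(=O)N1Br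
Why: Electrophilic aromatic bromination at C8 of ring A, the preferred free position of a 5,7-dimethoxychromone; one equivalent of NBS at low temperature should avoid attack at C6 and on the less activated anisole ring.

Step 11
Reactants: 19 8-bromo-5,7-dimethoxy-3-(4-methoxyphenyl)-4H-chromen-4-one
Product: 21 8-hydroxy-5,7-dimethoxy-3-(4-methoxyphenyl)-4H-chromen-4-one, via pinacol boronate 20 (not isolated)
Conditions: B2pin2, Pd(OAc)2 (cat.), SPhos, KOAc, dioxane, 90 °C; then NaBO3·4H2O, THF/H2O, rt
Reagents that add atoms: sodium perborate (oxygen at C8), [Na+].[Na+].O[B-]1(O)OO[B-](O)(O)OO1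
Why: Miyaura borylation of the aryl bromide (zerovalent palladium carrying a bulky biaryl phosphine copes with the two ortho substituents) followed by perborate oxidation of the C–B bond, in which the aryl group migrates from boron to oxygen at the same carbon; the mild oxidant spares the base-sensitive pyranone.

Step 12
Reactants: 16 3-(4-bromophenyl)-8-chloro-5,7-dimethoxy-4H-chromen-4-one; 21 8-hydroxy-5,7-dimethoxy-3-(4-methoxyphenyl)-4H-chromen-4-one
Product: 22 8-chloro-3-(4-{[5,7-dimethoxy-3-(4-methoxyphenyl)-4-oxo-4H-chromen-8-yl]oxy}phenyl)-5,7-dimethoxy-4H-chromen-4-one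
Conditions: CuI (10 mol%), picolinic acid (20 mol%), K3PO4, DMSO, 90 °C
Reagents that add atoms: none
Why: Ullmann-type C–O coupling: the picolinate-ligated copper phenoxide formed from 21 reacts with the aryl bromide of 16, a ligand system known to tolerate phenols with two ortho substituents, while the aryl chloride at C8 is inert to copper catalysis at this temperature.

Step 13
Reactants: 22 8-chloro-3-(4-{[5,7-dimethoxy-3-(4-methoxyphenyl)-4-oxo-4H-chromen-8-yl]oxy}phenyl)-5,7-dimethoxy-4H-chromen-4-one
Product: 23 8-chloro-3-(4-{[5,7-dihydroxy-3-(4-hydroxyphenyl)-4-oxo-4H-chromen-8-yl]oxy}phenyl)-5,7-dihydroxy-4H-chromen-4-one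
Conditions: BBr3 (excess), CH2Cl2, −78 °C → rt; then MeOH, H2O
Reagents that add atoms: none
Why: Lewis-acid demethylation: BBr3 coordinates each methoxy oxygen and bromide removes the methyl group by SN2, whereas the diaryl ether, the aryl chloride and both pyranones are untouched, and aqueous work-up hydrolyses the aryl borates to the five phenols.

Compound list
1 | 3,5-dimethoxyphenol | COc1cc(O)cc(OC)c1 | starting material
2 | 3,5-dimethoxyphenyl isopropylcarbamate | COc1cc(OC(=O)NC(C)C)cc(OC)c1 | intermediate
3 | 3,5-dimethoxyphenyl N-(tert-butyldimethylsilyl)-N-isopropylcarbamate | COc1cc(OC(=O)N(C(C)C)[Si](C)(C)C(C)(C)C)cc(OC)c1 | intermediate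
4 | 2-lithio-3,5-dimethoxyphenyl N-(tert-butyldimethylsilyl)-N-isopropylcarbamate | [Li]c1c(OC)cc(OC)cc1OC(=O)N(C(C)C)[Si](C)(C)C(C)(C)C | intermediate
5 | 3,5-dimethoxy-2-(trimethylsilyl)phenyl N-(tert-butyldimethylsilyl)-N-isopropylcarbamate | COc1cc(OC)c([Si](C)(C)C)c(OC(=O)N(C(C)C)[Si](C)(C)C(C)(C)C)c1 | intermediate
6 | 3,5-dimethoxy-2-(trimethylsilyl)phenyl isopropylcarbamate | COc1cc(OC)c([Si](C)(C)C)c(OC(=O)NC(C)C)c1 | intermediate
7 | 3,5-dimethoxy-2-(trimethylsilyl)phenol | COc1cc(O)c([Si](C)(C)C)c(OC)c1 | intermediate
8 | 3,5-dimethoxy-2-(trimethylsilyl)phenyl trifluoromethanesulfonate | COc1cc(OC)c([Si](C)(C)C)c(OS(=O)(=O)C(F)(F)F)c1 | intermediate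
9 | methyl 4-bromophenylacetate | COC(=O)Cc1ccc(Br)cc1 | starting material
10 | methyl (Z)-2-(4-bromophenyl)-3-hydroxyacrylate | O/C=C(/c1ccc(Br)cc1)C(=O)OC | intermediate
11 | methyl (E)-2-(4-bromophenyl)-3-methoxyacrylate | CO/C=C(\c1ccc(Br)cc1)C(=O)OC | intermediate
12 | (E)-2-(4-bromophenyl)-3-methoxyacrylic acid | CO/C=C(\c1ccc(Br)cc1)C(=O)O | intermediate
13 | 3,5-dimethoxybenzyne (1,2-didehydro-3,5-dimethoxybenzene) | COC1=CC(OC)=CC#C1 | intermediate
14 | cesium 2-[(E)-2-(4-bromophenyl)-3-methoxyacryloyl]-3,5-dimethoxyphenolate | [Cs+].CO/C=C(\c1ccc(Br)cc1)C(=O)c1c([O-])cc(OC)cc1OC | intermediate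
15 | 3-(4-bromophenyl)-5,7-dimethoxy-4H-chromen-4-one | O=c1c(-c2ccc(Br)cc2)coc2cc(OC)cc(OC)c12 | intermediate
16 | 3-(4-bromophenyl)-8-chloro-5,7-dimethoxy-4H-chromen-4-one | O=c1c(-c2ccc(Br)cc2)coc2c(Cl)c(OC)cc(OC)c12 | intermediate
17 | genistein, 5,7-dihydroxy-3-(4-hydroxyphenyl)-4H-chromen-4-one | O=c1c(-c2ccc(O)cc2)coc2cc(O)cc(O)c12 | starting material
18 | 5,7-dimethoxy-3-(4-methoxyphenyl)-4H-chromen-4-one | O=c1c(-c2ccc(OC)cc2)coc2cc(OC)cc(OC)c12 | intermediate
19 | 8-bromo-5,7-dimethoxy-3-(4-methoxyphenyl)-4H-chromen-4-one | O=c1c(-c2ccc(OC)cc2)coc2c(Br)c(OC)cc(OC)c12 | intermediate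
20 | 5,7-dimethoxy-3-(4-methoxyphenyl)-8-(4,4,5,5-tetramethyl-1,3,2-dioxaborolan-2-yl)-4H-chromen-4-one | O=c1c(-c2ccc(OC)cc2)coc2c(B3OC(C)(C)C(C)(C)O3)c(OC)cc(OC)c12 | intermediate
21 | 8-hydroxy-5,7-dimethoxy-3-(4-methoxyphenyl)-4H-chromen-4-one | O=c1c(-c2ccc(OC)cc2)coc2c(O)c(OC)cc(OC)c12 | intermediate
22 | 8-chloro-3-(4-{[5,7-dimethoxy-3-(4-methoxyphenyl)-4-oxo-4H-chromen-8-yl]oxy}phenyl)-5,7-dimethoxy-4H-chromen-4-one | O=c1c(-c2ccc(Oc3c(OC)cc(OC)c4c(=O)c(-c5ccc(OC)cc5)coc34)cc2)coc2c(Cl)c(OC)cc(OC)c12 | intermediate
23 | 8-chloro-3-(4-{[5,7-dihydroxy-3-(4-hydroxyphenyl)-4-oxo-4H-chromen-8-yl]oxy}phenyl)-5,7-dihydroxy-4H-chromen-4-one, bisoflavolin I | O=c1c(-c2ccc(Oc3c(O)cc(O)c4c(=O)c(-c5ccc(O)cc5)coc34)cc2)coc2c(Cl)c(O)cc(O)c12 | target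

Total step count: 13

Longest linear sequence: 7 steps (1 → 2 → 6 → 8 → 15 → 16 → 22 → 23; the branch from 9 is equally long, the branch from 17 has 5 steps)

Steps most likely to fail

Step 7. The aryl anion formed after O-arylation may be protonated before it transfers the acyl group, which would stop at simple O-arylation of the acid. The low electrophilicity of the vinylogous carbonate carbonyl could slow the acyl shift further, and fluoride or expelled methoxide may consume the aryne. In that case ring C would be built by the classical deoxybenzoin route, setting out from 9 and 1. Ester 9 is saponified (LiOH, THF/H2O) to 4-bromophenylacetic acid F1. This acid acylates phenol 1 ortho to the hydroxyl in neat BF3·OEt2 at 85 °C (Friedel–Crafts acylation with Fries-type ortho delivery) to give 2-(4-bromophenyl)-1-(2-hydroxy-4,6-dimethoxyphenyl)ethan-1-one F2. Addition of DMF and MsCl to the same BF3 solution introduces the C2 carbon by Vilsmeier-type formylation of the methylene and closes the pyranone, which returns to the route at 15.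

Step 12. Coupling may stall because the copper phenoxide of 21 is crowded on both sides, and prolonged heating with base may open a pyranone ring by attack at C2. The polarity of the aryl partner would then be reversed, setting out from 16. Miyaura borylation (B2pin2, PdCl2(dppf), KOAc, dioxane, 80 °C), in which the bromide reacts and the hindered chloride does not, should give 8-chloro-5,7-dimethoxy-3-[4-(4,4,5,5-tetramethyl-1,3,2-dioxaborolan-2-yl)phenyl]-4H-chromen-4-one F3. Chan–Lam–Evans oxidative etherification of F3 with phenol 21 (Cu(OAc)2, pyridine, 4 Å MS, air, CH2Cl2, rt) forms the same C–O bond at room temperature with a weak amine base and comes back to the route at 22.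

Step 8. Chlorination may be imperfectly site-selective between C8 and C6, or run on to a second chlorination. The chlorine would then be placed by directed metalation before the heterocycle exists, setting out from 2. N-Silylation and ortho-lithiation exactly as in step 2 (through 3 and 4), then quenching with C2Cl6 in place of TMSCl, gives 2-chloro-3,5-dimethoxyphenyl N-(tert-butyldimethylsilyl)-N-isopropylcarbamate F4, and acidic work-up gives 2-chloro-3,5-dimethoxyphenyl isopropylcarbamate F5. Cleavage with DBU/Et2NH in MeCN frees 2-chloro-3,5-dimethoxyphenol F6, in which the chlorine position is fixed by the lithiation site. Acylation of F6 with acid F1 in BF3·OEt2 at the free position ortho to the hydroxyl gives 2-(4-bromophenyl)-1-(3-chloro-2-hydroxy-4,6-dimethoxyphenyl)ethan-1-one F7. Ring closure of F7 with DMF/MsCl in the same medium returns to the route at 16.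

Further compounds
F1 | step 7 | 4-bromophenylacetic acid | OC(=O)Cc1ccc(Br)cc1
F2 | step 7 | 2-(4-bromophenyl)-1-(2-hydroxy-4,6-dimethoxyphenyl)ethan-1-one | COc1cc(O)c(C(=O)Cc2ccc(Br)cc2)c(OC)c1
F3 | step 12 | 8-chloro-5,7-dimethoxy-3-[4-(4,4,5,5-tetramethyl-1,3,2-dioxaborolan-2-yl)phenyl]-4H-chromen-4-one | COc1cc(OC)c2c(=O)c(-c3ccc(B4OC(C)(C)C(C)(C)O4)cc3)coc2c1Cl
F4 | step 8 | 2-chloro-3,5-dimethoxyphenyl N-(tert-butyldimethylsilyl)-N-isopropylcarbamate | COc1cc(OC)c(Cl)c(OC(=O)N(C(C)C)[Si](C)(C)C(C)(C)C)c1
F5 | step 8 | 2-chloro-3,5-dimethoxyphenyl isopropylcarbamate | COc1cc(OC)c(Cl)c(OC(=O)NC(C)C)c1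
F6 | step 8 | 2-chloro-3,5-dimethoxyphenol | COc1cc(O)c(Cl)c(OC)c1
F7 | step 8 | 2-(4-bromophenyl)-1-(3-chloro-2-hydroxy-4,6-dimethoxyphenyl)ethan-1-one | COc1cc(OC)c(C(=O)Cc2ccc(Br)cc2)c(O)c1Cl
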